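The route rests on cutting C5–C6 and C9–C10. These bonds tie the four-carbon bridge C6–C9 to the 1,3-carbons C5 (H) and C10 (CH3) of the cyclobutane C4–C5–C11–C10. Because these two carbons carry nothing else, joining them gives a bicyclo[1.1.0]butane. One radical strain-release annulation with a C6–C9 bromo ynone should then release the cyclobutane and close the seven-membered ring at once, leaving the C1 and C3 carboxyl carbons on the opposite face. The precursors are achiral di-tert-butyl exo,exo-1-methylbicyclobutane-2,4-dicarboxylate and 4-bromo-4-methylpent-1-yn-3-one. Asymmetric borylation at C9, Evans–Tishchenko reduction, acylation and an aldol closure of the cyclohexenone finish the target.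

Key step: step 5

Atom labels (used for every compound):
- C1 is the ketone carbon and C2=C3 the alkene, with CH3 on C3.
- The cyclobutane is C4–C5–C11–C10, with C4 on C3 and C11 on C1.
- C6 is the CMe2 on C5, C7 the senecioate carbinol, C8 the methylene and C9 the isovalerate carbinol.
- C10 is the methyl-bearing quaternary carbon.

Design remarks:
- tert-Butyl esters are used on the bicyclobutane. They should raise the exo preference of the second carbene transfer and resist the alkoxide media of the later steps. They also leave under acid, without base at C4–H and C11–H.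
- The ynone is made from bis(trimethylsilyl)acetylene, so that one silyl group is replaced and the other protects the terminus during the Lewis-acid step.
- The seven-membered ring is finished before the carboxyl groups are touched, so no carbon nucleophile ever meets the C7 enone.

Assumption: the sense of induction of the ferrocenyl diphosphine (step 6) and of the cinchona amine (step 12) cannot be derived from existing models for this bridged ring system. The hands named are working choices; the mirror-image ligand and the pseudo-enantiomeric amine are both commercial.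

Step 1
Reactants: 1 propyne; 2 tert-butyl diazoacetate
Product: 3 tert-butyl 2-methylcycloprop-2-ene-1-carboxylate (racemic)
Conditions: Rh2(OAc)4 (0.5 mol %), 1 (5 equiv, condensed), CH2Cl2, 0 °C, 2 added over 8 h
Reagents that add atoms: none
Why: Dirhodium-carbenoid [2+1] cyclopropenation of a terminal alkyne, in which excess alkyne and slow diazo feed suppress carbene dimerisation, and the racemic stereocentre is harmless because the next product is achiral.

Step 2
Reactants: 3 tert-butyl 2-methylcycloprop-2-ene-1-carboxylate; 2 tert-butyl diazoacetate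
Product: 4 di-tert-butyl exo,exo-1-methylbicyclo[1.1.0]butane-2,4-dicarboxylate (achiral; bridgeheads C5–H and C10–CH3, wing carbons C4 and C11)
Conditions: Rh2(OAc)4 (1 mol %), CH2Cl2, 0 °C, 2 (1.5 equiv) added over 12 h; chromatography on Et3N-deactivated silica
Reagents that add atoms: none
Why: Metal-carbenoid cyclopropanation of the strained cyclopropene C=C (second carbene addition to an alkyne, a known entry to bicyclobutane-2,4-dicarboxylates): the carbenoid approaches anti to the ester already present, which therefore ends exo, and its own bulky tert-butoxycarbonyl group turns away from the ring and also ends exo, any exo,endo isomer being removed by chromatography.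

Step 3
Reactants: 5 2-bromo-2-methylpropanoyl bromide; 6 bis(trimethylsilyl)acetylene
Product: 7 4-bromo-4-methyl-1-(trimethylsilyl)pent-1-yn-3-one
Conditions: AlCl3 (1.1 equiv), CH2Cl2, 0 °C; ice/aq. HCl quench
Reagents that add atoms: none
Why: Friedel–Crafts-type ipso-acylation of an alkynylsilane through a β-silyl vinyl cation, in which one Me3Si group is lost and the other stays to shield the ynone terminus from hydrogen halide addition.

Step 4
Reactants: 7 4-bromo-4-methyl-1-(trimethylsilyl)pent-1-yn-3-one
Product: 8 4-bromo-4-methylpent-1-yn-3-one (kept cold as a solution)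
Conditions: aq. Na2B4O7 (0.01 M, cat.), MeOH, 0 °C to rt, minutes; pentane extraction
Reagents that add atoms: none
Why: Protiodesilylation of an acyl-activated alkynylsilane under a near-neutral borate buffer, fast enough that the tertiary bromide, which has no enolisable α′-hydrogen and so no Favorskii path, and the free ynone should survive.

Step 5
Reactants: 4 di-tert-butyl exo,exo-1-methylbicyclo[1.1.0]butane-2,4-dicarboxylate; 8 4-bromo-4-methylpent-1-yn-3-one
Product: 9 di-tert-butyl 1,5,5-trimethyl-4-oxobicyclo[4.1.1]oct-2-ene-7,8-dicarboxylate, both esters anti to the four-carbon bridge (achiral; C7=O, C8=C9, esters on C4 and C11)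
Conditions: 4 (1.5 equiv, 0.4 M), fac-Ir(ppy)3 (1 mol %), 2,6-lutidine (1.5 equiv), degassed MeCN, 450 nm LEDs, 20 °C; 8 and diethyl 1,4-dihydro-2,6-dimethylpyridine-3,5-dicarboxylate (Hantzsch ester, 1.2 equiv) in MeCN/CH2Cl2 added together over 12 h
Reagents that add atoms: none
Why: Proposed new method: excited fac-Ir(ppy)3 cleaves the C–Br bond of 8 by electron transfer, the electrophilic tertiary α-keto radical at C6 enters the outer lobe of the C5–C10 bond at the hydrogen-bearing bridgehead C5, the central bond breaks, the nucleophilic tertiary radical left at C10 adds to the alkyne terminus C9, and the ring vinyl radical at C8 takes hydrogen from the dihydropyridine, whose oxidation returns the photocatalyst. The closest known reaction types are radical strain-release additions across the central bond of bicyclobutanes and of [1.1.1]propellane, reductive photoredox cyclisations of α-bromo carbonyl compounds, and the Lewis-acid annulation of acyl bicyclobutanes with dienol ethers to bicyclo[4.1.1]octanes. The cyclobutane C4–C5–C11–C10 is not closed but set free when the C5–C10 bond breaks, and the seven-membered ring (C5–C6–C7–C8–C9–C10 completed by C4 or by C11) closes 7-endo-dig, preferred to 6-exo-dig attack at C8 because C9 is the unsubstituted β-carbon of the ynone. C5 is set by backside entry on the concave face, anti to both exo esters, and C10 by the tether, which reaches only that same face, so the esters on C4 and C11 end cis to each other on the face opposite to the bridge and 9 keeps a mirror plane that makes absolute control unnecessary here. The step needs attack at C5 and not at C10, which the contrast of H against CH3 and the tertiary radical formed secure, and it needs ring closure to outrun hydrogen or bromine transfer and addition to a second ynone, which the gem-dimethyl group at C6, the polarity match between C10 and C9, the excess of 4 and the slow joint feed of 8 and the hydrogen donor secure. 2,6-Lutidine binds the hydrogen bromide that would otherwise open acid-labile 4.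

Step 6
Reactants: 9 di-tert-butyl 1,5,5-trimethyl-4-oxobicyclo[4.1.1]oct-2-ene-7,8-dicarboxylate
Product: 11 di-tert-butyl (9R)-2-hydroxy-1,5,5-trimethyl-4-oxobicyclo[4.1.1]octane-7,8-dicarboxylate (OH on C9; esters anti to the bridge), via C9 pinacol boronate 10 (not isolated)
Conditions: CuCl (5 mol %), NaOtBu (10 mol %), (R,S)-Josiphos SL-J001 (6 mol %), B2pin2 (1.1 equiv), MeOH (2 equiv), THF, rt; then NaBO3·4H2O (5 equiv), THF/H2O, rt
Reagents that add atoms: bis(pinacolato)diboron CC1(C)OB(OC1(C)C)B1OC(C)(C)C(C)(C)O1; sodium perborate [Na+].[Na+].O[B-]1(O)OO[B-](O)(O)OO1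
Why: Copper-catalysed enantioselective conjugate borylation followed by stereoretentive C–B oxidation: the two faces of the C8=C9 bond of achiral 9 are enantiotopic, so the chiral phosphine–copper boryl species alone decides C9 (R) and thereby makes C4 and C11 different, while the tert-butyl esters ignore the alkoxide/methanol medium.

Step 7
Reactants: 11 (9R)-hydroxy ketone diester; 12 3-methylbutanal (isovaleraldehyde)
Product: 13 di-tert-butyl (7R,9R)-4-hydroxy-1,5,5-trimethyl-2-(3-methylbutanoyloxy)bicyclo[4.1.1]octane-7,8-dicarboxylate (free OH on C7, isovalerate on O9, the two oxygens trans on the seven-membered ring)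
Conditions: SmI2 (0.3 equiv, 0.1 M in THF), 12 (6 equiv), THF, −10 °C, dark
Reagents that add atoms: none
Why: Evans–Tishchenko reduction: the C9 hemiacetal alkoxide of 12, bound to trivalent samarium, passes its hydride to C7 through a six-membered chelate on the face that carries O9, which sets C7 (R) with the new hydroxyl trans (1,3-anti) to O9 and leaves the isovalerate on O9 in the same operation.

Step 8
Reactants: 13 C7 alcohol C9 isovalerate; 14 3-methylbut-2-enoyl chloride (senecioyl chloride)
Product: 15 di-tert-butyl (7R,9R)-1,5,5-trimethyl-2-(3-methylbutanoyloxy)-4-(3-methylbut-2-enoyloxy)bicyclo[4.1.1]octane-7,8-dicarboxylate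
Conditions: 14 (3 equiv), pyridine (6 equiv), DMAP (0.2 equiv), CH2Cl2, 0 to 40 °C
Reagents that add atoms: none
Why: DMAP-catalysed acylation of the only free hydroxyl, with pyridine instead of a trialkylamine to keep vinylketene formation and double-bond migration of the senecioyl unit low, and with no stereocentre touched.

Step 9
Reactants: 15 tetraester
Product: 16 (7R,9R)-1,5,5-trimethyl-2-(3-methylbutanoyloxy)-4-(3-methylbut-2-enoyloxy)bicyclo[4.1.1]octane-7,8-dicarboxylic acid
Conditions: CF3CO2H/CH2Cl2 (1:2), 0 °C to rt; toluene azeotrope
Reagents that add atoms: none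
Why: Acidolysis of tert-butyl esters by loss of isobutene, which leaves the two secondary alkyl esters intact and, being base-free, cannot epimerise C4–H or C11–H.

Step 10
Reactants: 16 diacid
Product: 17 bis(S-ethyl) 7,8-dicarbothioate of 16 (COSEt on C4 and on C11)
Conditions: EtSH (4 equiv), EDC·HCl (3 equiv), DMAP (0.5 equiv), CH2Cl2, 0 °C to rt
Reagents that add atoms: ethanethiol CCS
Why: Steglich-type thioesterification, in which carbodiimide activation and DMAP acyl transfer convert both hindered carboxyl groups one after the other without strong base and without touching the alkyl esters or the β,β-disubstituted enoate.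

Step 11
Reactants: 17 bis(thioester)
Product: 18 (7R,9R)-7,8-diacetyl-1,5,5-trimethyl-2-(3-methylbutanoyloxy)-4-(3-methylbut-2-enoyloxy)bicyclo[4.1.1]octane (acetyl on C4 and on C11, cis to each other, anti to the bridge)
Conditions: MeZnCl (4 equiv, 2 M in THF), PdCl2(PPh3)2 (10 mol %), toluene, rt
Reagents that add atoms: methylzinc chloride C[Zn]Cl
Why: Fukuyama ketone synthesis, in which zerovalent palladium inserts only into the acyl–sulfur bonds and the methylzinc reagent is inert to the alkyl esters, the enoate and the methyl ketones formed.

Step 12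
Reactants: 18 diacetyl diester
Product: 20 CNP0214473.1 = (4R,5S,7R,9R,10R,11R)-9-(3-methylbutanoyloxy)-7-(3-methylbut-2-enoyloxy)longipin-2-en-1-one, via C3 ketol 19 (not isolated)
Conditions: 9-amino-9-deoxy-epi-quinine (20 mol %), AcOH (40 mol %), 4 Å molecular sieves, toluene, 25 to 45 °C
Reagents that add atoms: none
Why: Amine-catalysed intramolecular aldol condensation of the desymmetrising 2,6-heptanedione-to-3-methylcyclohexenone type: the two acetyl groups are held 1,3-diaxial on the cyclobutane face opposite to the bridge, the chiral primary amine takes the acetyl on C11 (the side of O9) as enamine donor (its CH3 becomes C2) and the acetyl on C4 as acceptor (C3), loss of water removes the transient C3 centre, and the wrong-way product is a separable diastereomer.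

Compound list
1 | propyne | CC#C | starting material
2 | tert-butyl diazoacetate | CC(C)(C)OC(=O)C=[N+]=[N-] | starting material
3 | tert-butyl 2-methylcycloprop-2-ene-1-carboxylate (racemic) | CC1=CC1C(=O)OC(C)(C)C | intermediate
4 | di-tert-butyl exo,exo-1-methylbicyclo[1.1.0]butane-2,4-dicarboxylate | CC(C)(C)OC(=O)[C@@H]1[C@@H]2[C@@]1(C)[C@H]2C(=O)OC(C)(C)C | intermediate
5 | 2-bromo-2-methylpropanoyl bromide | CC(C)(Br)C(=O)Br | starting material
6 | bis(trimethylsilyl)acetylene | C[Si](C)(C)C#C[Si](C)(C)C | starting material
7 | 4-bromo-4-methyl-1-(trimethylsilyl)pent-1-yn-3-one | CC(C)(Br)C(=O)C#C[Si](C)(C)C | intermediate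
8 | 4-bromo-4-methylpent-1-yn-3-one | CC(C)(Br)C(=O)C#C | intermediate
9 | di-tert-butyl 1,5,5-trimethyl-4-oxobicyclo[4.1.1]oct-2-ene-7,8-dicarboxylate, esters anti to the bridge | O=C1C=C[C@@]2(C)[C@H](C(=O)OC(C)(C)C)[C@@H](C1(C)C)[C@@H]2C(=O)OC(C)(C)C | intermediate
10 | (9R)-C9 pinacol boronate of the saturated ketone diester | O=C1C[C@@H](B3OC(C)(C)C(C)(C)O3)[C@@]2(C)[C@H](C(=O)OC(C)(C)C)[C@@H](C1(C)C)[C@@H]2C(=O)OC(C)(C)C | intermediate
11 | (9R)-9-hydroxy-7-oxo diester | O=C1C[C@@H](O)[C@@]2(C)[C@H](C(=O)OC(C)(C)C)[C@@H](C1(C)C)[C@@H]2C(=O)OC(C)(C)C | intermediate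
12 | 3-methylbutanal | CC(C)CC=O | starting material
13 | (7R,9R)-7-hydroxy-9-isovaleryloxy diester | O[C@@H]1C[C@@H](OC(=O)CC(C)C)[C@@]2(C)[C@H](C(=O)OC(C)(C)C)[C@@H](C1(C)C)[C@@H]2C(=O)OC(C)(C)C | intermediate
14 | 3-methylbut-2-enoyl chloride | CC(C)=CC(=O)Cl | starting material
15 | (7R,9R)-7-senecioyloxy-9-isovaleryloxy di-tert-butyl ester | CC(C)=CC(=O)O[C@@H]1C[C@@H](OC(=O)CC(C)C)[C@@]2(C)[C@H](C(=O)OC(C)(C)C)[C@@H](C1(C)C)[C@@H]2C(=O)OC(C)(C)C | intermediate
16 | corresponding C4,C11-dicarboxylic acid | CC(C)=CC(=O)O[C@@H]1C[C@@H](OC(=O)CC(C)C)[C@@]2(C)[C@H](C(=O)O)[C@@H](C1(C)C)[C@@H]2C(=O)O | intermediate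
17 | corresponding bis(S-ethyl thioester) | CC(C)=CC(=O)O[C@@H]1C[C@@H](OC(=O)CC(C)C)[C@@]2(C)[C@H](C(=O)SCC)[C@@H](C1(C)C)[C@@H]2C(=O)SCC | intermediate
18 | corresponding C4,C11-diacetyl compound | CC(C)=CC(=O)O[C@@H]1C[C@@H](OC(=O)CC(C)C)[C@@]2(C)[C@H](C(C)=O)[C@@H](C1(C)C)[C@@H]2C(C)=O | intermediate
19 | C3 ketol (3-hydroxy-longipinan-1-one diester; C3 configuration open, centre lost on dehydration) | CC(C)=CC(=O)O[C@@H]1C[C@@H](OC(=O)CC(C)C)[C@@]2(C)[C@@H]3C(=O)CC(C)(O)[C@H]2[C@@H]3C1(C)C | intermediate
20 | CNP0214473.1, (4R,5S,7R,9R,10R,11R)-9-isovaleryloxy-7-senecioyloxylongipin-2-en-1-one | CC(C)=CC(=O)O[C@@H]1C[C@@H](OC(=O)CC(C)C)[C@@]2(C)[C@@H]3C(=O)C=C(C)[C@H]2[C@@H]3C1(C)C | target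

Total step count: 12.
Longest linear sequence: 10 steps (1, 2, 5–12). The branch 3, 4 joins at step 5 and is equally long.

Steps most likely to fail

Step 5. The α-keto radical may be reduced before it reaches the strained bond. Closure of the C10 radical on the rigid, linear alkyne may also be slower than hydrogen or bromine transfer. The fallback separates the two bond formations, uses a flexible alkene acceptor, and relies on known reaction types only. It sets out from 4 and 5 and returns at 9.
- Acylation of ethylene with 5 (AlBr3, CH2Cl2, 0 °C) gives 1,4-dibromo-4-methylpentan-3-one F1.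
- Kharasch-type atom-transfer addition of its tertiary C–Br bond across C5–C10 of 4 follows (Et3B/air, CH2Cl2, F1 in excess so that bromine transfer is fast). It gives the cyclobutyl bromide di-tert-butyl 2-bromo-4-(5-bromo-2-methyl-3-oxopentan-2-yl)-2-methylcyclobutane-1,3-dicarboxylate F2, whose C10 epimers both serve.
- Et3N at 0 °C removes hydrogen bromide from the β-bromoethyl ketone only and gives the vinyl ketone F3.
- Bu3SnH/AIBN in benzene at high dilution regenerates the C10 radical. It closes 7-endo-trig on the acryloyl terminus to the saturated di-tert-butyl 1,5,5-trimethyl-4-oxobicyclo[4.1.1]octane-7,8-dicarboxylate F4.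
- IBX in DMSO, or silyl enol ether formation and Pd(OAc)2 (Saegusa–Ito), dehydrogenates C8–C9, the only enolisable side, to 9.

Step 2. The metal may open the cyclopropene or isomerise the bicyclobutane to dienes. Carbene dimerisation may outrun transfer to the hindered C=C, or the exo preference may be weak. The fallback replaces carbenoid transfer by a metal-free cycloaddition and nitrogen extrusion. It sets out from 3 and 2 and returns at 4.
- 1,3-Dipolar cycloaddition of 2 to the strained C=C of 3 (Et2O, rt, dark) occurs anti to the ester. It gives di-tert-butyl 1-methyl-2,3-diazabicyclo[3.1.0]hex-2-ene-4,6-dicarboxylate F5; either regiochemistry leads to the same bicyclobutane.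
- F5 is irradiated at once (350 nm, −40 °C, pentane/Et2O). Loss of nitrogen and closure of the 1,3-diradical should give 4, which is separated from its exo,endo isomer.

Step 12. The amine may fail to distinguish the two acetyl groups, or enamine formation at the hindered ketones may stall. The fallback differentiates the two carboxyl carbons before ring closure and closes the ring irreversibly. It sets out from 16 and returns at 20.
- Trifluoroacetic anhydride (CH2Cl2, 0 °C) gives the bridged cyclic anhydride F6.
- Catalyst-controlled ring-opening methylation of the anhydride follows (Me2Zn, [Rh(cod)Cl]2, tBu-PHOX of the hand that leads to F7, THF). It gives the keto acid F7, with acetyl on C4 and CO2H on C11.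
- Activation with 1,1'-carbonyldiimidazole is followed by decarboxylative C-acylation of diethylphosphonoacetic acid (MgCl2, Et3N, MeCN). This gives the β-ketophosphonate F8.
- Intramolecular Horner–Wadsworth–Emmons closure under Masamune–Roush conditions (LiCl, DBU, MeCN) forms C2=C3 and gives 20.

Further compounds
F1 | step 5 | 1,4-dibromo-4-methylpentan-3-one | CC(C)(Br)C(=O)CCBr
F2 | step 5 | di-tert-butyl 2-bromo-4-(5-bromo-2-methyl-3-oxopentan-2-yl)-2-methylcyclobutane-1,3-dicarboxylate (esters cis to each other, trans to the C5 side chain; C10 epimers) | CC1(Br)[C@H](C(=O)OC(C)(C)C)[C@@H](C(C)(C)C(=O)CCBr)[C@@H]1C(=O)OC(C)(C)C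
F3 | step 5 | di-tert-butyl 2-bromo-2-methyl-4-(2-methyl-3-oxopent-4-en-2-yl)cyclobutane-1,3-dicarboxylate (same relative configuration; C10 epimers) | CC1(Br)[C@H](C(=O)OC(C)(C)C)[C@@H](C(C)(C)C(=O)C=C)[C@@H]1C(=O)OC(C)(C)C
F4 | step 5 | di-tert-butyl 1,5,5-trimethyl-4-oxobicyclo[4.1.1]octane-7,8-dicarboxylate, esters anti to the bridge | O=C1CC[C@@]2(C)[C@H](C(=O)OC(C)(C)C)[C@@H](C1(C)C)[C@@H]2C(=O)OC(C)(C)C
F5 | step 2 | di-tert-butyl 1-methyl-2,3-diazabicyclo[3.1.0]hex-2-ene-4,6-dicarboxylate (racemic; C6 ester anti to the diazene ring; C4 open) | C[C@]12N=NC(C(=O)OC(C)(C)C)[C@H]1[C@@H]2C(=O)OC(C)(C)C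
F6 | step 12 | cyclic anhydride of 16 (C11–CO–O–CO–C4) | CC(C)=CC(=O)O[C@@H]1C[C@@H](OC(=O)CC(C)C)[C@@]2(C)[C@@H]3C(=O)OC(=O)[C@H]2[C@@H]3C1(C)C
F7 | step 12 | keto acid, acetyl on C4 and CO2H on C11 | CC(C)=CC(=O)O[C@@H]1C[C@@H](OC(=O)CC(C)C)[C@@]2(C)[C@H](C(=O)O)[C@@H](C1(C)C)[C@@H]2C(C)=O
F8 | step 12 | β-ketophosphonate, (EtO)2P(O)CH2C(=O) on C11 and acetyl on C4 | CC(C)=CC(=O)O[C@@H]1C[C@@H](OC(=O)CC(C)C)[C@@]2(C)[C@H](C(=O)CP(=O)(OCC)OCC)[C@@H](C1(C)C)[C@@H]2C(C)=O
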